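**Retrosynthetic overview**
1. Target ← desilylation ← ring A by ring-closing metathesis (RCM), which forms the bridgehead C10=C11 alkene of the bicyclo[4.4.1]undecene last, from a 6–7 bicycle carrying a (5E)-hepta-1,5-dien-2-yl arm and an exocyclic methylidene.
2. Ring B (7-membered) ← RCM of a terminal vinyl group onto the exocyclic 1,3-diene of ring C; the s-cis diene left behind is 1,4-hydrogenated to the tetrasubstituted methyl alkene.
3. Fragment union and both ring-fusion stereocentres ← chair Claisen rearrangement of a (Z)-enol ether made by Takai–Utimoto alkylidenation of an allylic ester.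
4. Fragments: ring C dienyl alcohol 8 (from (S)-citronellal and methyl vinyl ketone by organocatalytic Michael/aldol), (4E)-hex-4-enoic acid 13, gem-dibromide 22.
5. Ring order: C → B → A.

Assumption: but-3-en-2-ol (9) is used as the racemate (its stereocentre is destroyed in step 6), and 23 is drawn as the geminal dizinc species usually written for the Takai–Utimoto reagent.
Abbreviation in names: TBDPS = tert-butyl(diphenyl)silyl.

**Route**

Step 1
Reactants: 1 (S)-citronellal; 2 methyl vinyl ketone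
Product: 4 (4S)-4-[(2S)-6-methylhept-5-en-2-yl]cyclohex-2-en-1-one, via Michael adduct 3 (not isolated)
Conditions: (S)-2-[diphenyl(trimethylsilyloxy)methyl]pyrrolidine (10 mol%), ethyl 3,4-dihydroxybenzoate (20 mol%), neat, 4 °C; then LiOH, i-PrOH, 25 °C
Reagents that add atoms: none
Why: Enamine-catalysed Michael addition with the enone entering anti to the CPh2OSiMe3 group sets the new (S) centre under catalyst control, and a base-mediated intramolecular aldol condensation then closes ring C while the citronellal methyl centre is carried through unchanged.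

Step 2
Reactants: 4 (4S)-4-[(2S)-6-methylhept-5-en-2-yl]cyclohex-2-en-1-one
Product: 5 (4S)-4-[(2S,5E)-7-hydroxy-6-methylhept-5-en-2-yl]cyclohex-2-en-1-one
Conditions: SeO2 (20 mol%), t-BuOOH, salicylic acid (10 mol%), CH2Cl2, 25 °C
Reagents that add atoms: selenium dioxide, O=[Se]=O (oxygen carrier); tert-butyl hydroperoxide, CC(C)(C)OO (terminal oxidant)
Why: Sharpless SeO2/t-BuOOH allylic oxidation (ene reaction then [2,3]-shift) attacks only the electron-rich trisubstituted alkene at its (E)-methyl group, giving the E allylic alcohol while the electron-poor enone is inert.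

Step 3
Reactants: 5 (4S)-4-[(2S,5E)-7-hydroxy-6-methylhept-5-en-2-yl]cyclohex-2-en-1-one
Product: 6 (4S)-4-[(2S,5E)-6-methyl-7-(TBDPS-oxy)hept-5-en-2-yl]cyclohex-2-en-1-one
Conditions: t-BuPh2SiCl, imidazole, DMF, 0 → 25 °C
Reagents that add atoms: tert-butyl(chloro)diphenylsilane, CC(C)(C)[Si](Cl)(c1ccccc1)c1ccccc1
Why: Standard silylation of the primary allylic alcohol gives an ether that survives ylides, low-valent metal reagents, hydrogenation and metathesis.

Step 4
Reactants: 6 (4S)-4-[(2S,5E)-6-methyl-7-(TBDPS-oxy)hept-5-en-2-yl]cyclohex-2-en-1-one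
Product: 7 (4S)-2-(hydroxymethyl)-4-[(2S,5E)-6-methyl-7-(TBDPS-oxy)hept-5-en-2-yl]cyclohex-2-en-1-one
Conditions: 37% aq. HCHO, DMAP (30 mol%), THF/H2O, 25 °C
Reagents that add atoms: formaldehyde, C=O
Why: Morita–Baylis–Hillman reaction (DMAP conjugate addition, aldol with formaldehyde, E1cB release of the catalyst) hydroxymethylates C2 without touching the C4 stereocentre.

Step 5
Reactants: 7 (4S)-2-(hydroxymethyl)-4-[(2S,5E)-6-methyl-7-(TBDPS-oxy)hept-5-en-2-yl]cyclohex-2-en-1-one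
Product: 8 {(3S)-3-[(2S,5E)-6-methyl-7-(TBDPS-oxy)hept-5-en-2-yl]-6-methylidenecyclohex-1-en-1-yl}methanol
Conditions: Ph3PCH3Br, KOtBu (excess), THF, 0 → 25 °C
Reagents that add atoms: methylidene(triphenyl)phosphorane, C=P(c1ccccc1)(c1ccccc1)c1ccccc1
Why: Wittig methylenation of the enone carbonyl (one extra equivalent of ylide is spent on the hydroxyl) removes the ketone before the alkylidenation step and installs the carbon that later becomes the ring C methyl group.

Step 6
Reactants: 9 but-3-en-2-ol; 10 triethyl orthoacetate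
Product: 12 ethyl (4E)-hex-4-enoate, via ketene acetal 11 (not isolated)
Conditions: EtCO2H (cat.), 140 °C, EtOH distilled off
Reagents that add atoms: none
Why: Johnson–Claisen rearrangement through a chair transition state with the methyl group equatorial gives the E alkene selectively.

Step 7
Reactants: 12 ethyl (4E)-hex-4-enoate
Product: 13 (4E)-hex-4-enoic acid
Conditions: LiOH, THF/H2O, 25 °C; then aq. HCl
Reagents that add atoms: lithium hydroxide, [Li+].[OH-]
Why: Simple saponification of an unhindered ester.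

Step 8
Reactants: 8 {(3S)-3-[(2S,5E)-6-methyl-7-(TBDPS-oxy)hept-5-en-2-yl]-6-methylidenecyclohex-1-en-1-yl}methanol; 13 (4E)-hex-4-enoic acid
Product: 14 {(3S)-3-[(2S,5E)-6-methyl-7-(TBDPS-oxy)hept-5-en-2-yl]-6-methylidenecyclohex-1-en-1-yl}methyl (4E)-hex-4-enoate
Conditions: EDC·HCl, DMAP (cat.), CH2Cl2, 0 → 25 °C
Reagents that add atoms: none
Why: Steglich-type carbodiimide esterification of a primary allylic alcohol proceeds under neutral conditions that leave the diene untouched.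

Step 9
Reactants: 15 pent-4-en-1-ol
Product: 16 pent-4-enal
Conditions: TEMPO (10 mol%), PhI(OAc)2, CH2Cl2, 25 °C
Reagents that add atoms: none
Why: TEMPO/oxoammonium oxidation stops cleanly at the volatile aldehyde.

Step 10
Reactants: 16 pent-4-enal
Product: 17 2-methylidenepent-4-enal
Conditions: 37% aq. HCHO, pyrrolidine (10 mol%), EtCO2H (10 mol%), i-PrOH, 45 °C
Reagents that add atoms: formaldehyde, C=O
Why: Amine-catalysed Mannich-type condensation with formaldehyde followed by elimination gives the α-methylene aldehyde.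

Step 11
Reactants: 17 2-methylidenepent-4-enal
Product: 18 2-methylidenepent-4-en-1-ol
Conditions: NaBH4, CeCl3·7H2O, MeOH, 0 °C
Reagents that add atoms: none
Why: Luche reduction delivers hydride 1,2 to the enal and leaves both alkenes intact.

Step 12
Reactants: 18 2-methylidenepent-4-en-1-ol
Product: 19 2-(bromomethyl)penta-1,4-diene
Conditions: PBr3, pyridine (cat.), Et2O, 0 °C
Reagents that add atoms: phosphorus tribromide, BrP(Br)Br
Why: Bromide displaces the phosphite ester of the primary allylic alcohol, and direct and allylic (SN2') attack give the same product because the allyl unit is symmetric.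

Step 13
Reactants: 19 2-(bromomethyl)penta-1,4-diene; 20 dibromomethane
Product: 22 1,1-dibromo-3-methylidenehex-5-ene, via dibromomethyllithium 21 (not isolated)
Conditions: LiN(i-Pr)2, THF/Et2O, −95 °C; then 19, −95 → −40 °C
Reagents that add atoms: none
Why: Low-temperature deprotonation of CH2Br2 gives the carbenoid LiCHBr2, which is alkylated by the reactive allylic bromide in an SN2 reaction before it can decompose.

Step 14
Reactants: 14 {(3S)-3-[(2S,5E)-6-methyl-7-(TBDPS-oxy)hept-5-en-2-yl]-6-methylidenecyclohex-1-en-1-yl}methyl (4E)-hex-4-enoate; 22 1,1-dibromo-3-methylidenehex-5-ene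
Product: 25 (6S,10E)-6-{(1R,6S)-6-[(2S,5E)-6-methyl-7-(TBDPS-oxy)hept-5-en-2-yl]-2,3-dimethylidenecyclohexyl}-4-methylidenedodeca-1,10-dien-7-one, via geminal dizinc reagent 23 (not isolated), via (Z)-enol ether 24 (not isolated)
Conditions: Zn, PbCl2 (cat.), TiCl4, TMEDA, THF, 25 °C; filtration through basic Al2O3; then PhMe, 110 °C
Reagents that add atoms: none
Why: Takai–Utimoto alkylidenation turns the ester into the (Z)-enol ether, and the Claisen rearrangement then runs through a chair transition state (enol-ether chain cis to oxygen axial, ring branch equatorial) on the alkene face anti to the C6 side chain, which sets both new centres (6S on the chain, 1R on the ring) with the relative and absolute configuration of the target.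

Step 15
Reactants: 25 (6S,10E)-6-{(1R,6S)-6-[(2S,5E)-6-methyl-7-(TBDPS-oxy)hept-5-en-2-yl]-2,3-dimethylidenecyclohexyl}-4-methylidenedodeca-1,10-dien-7-one
Product: 26 (4E)-1-{(6S,7R,8S)-8-[(2S,5E)-6-methyl-7-(TBDPS-oxy)hept-5-en-2-yl]-4,11-dimethylidenebicyclo[5.4.0]undec-1-en-6-yl}hex-4-en-1-one
Conditions: second-generation Hoveyda–Grubbs catalyst RuCl2(H2IMes)(=CH-C6H4-2-O-i-Pr) (10 mol%), CH2Cl2 (0.002 M), 40 °C
Reagents that add atoms: none
Why: In this ring-closing metathesis the carbene forms at the only monosubstituted alkene and closes onto the adjacent diene terminus to give seven-membered ring B, while the internal E alkene and the other 1,1-disubstituted alkenes react more slowly and no stereocentre is touched.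

Step 16
Reactants: 26 (4E)-1-{(6S,7R,8S)-8-[(2S,5E)-6-methyl-7-(TBDPS-oxy)hept-5-en-2-yl]-4,11-dimethylidenebicyclo[5.4.0]undec-1-en-6-yl}hex-4-en-1-one
Product: 27 (4E)-1-{(6S,7R,8S)-11-methyl-8-[(2S,5E)-6-methyl-7-(TBDPS-oxy)hept-5-en-2-yl]-4-methylidenebicyclo[5.4.0]undec-1(11)-en-6-yl}hex-4-en-1-one
Conditions: Cr(CO)3(η6-C10H8) (20 mol%), H2 (70 atm), acetone, 25 °C
Reagents that add atoms: none
Why: Arene–Cr(CO)3-catalysed 1,4-hydrogenation binds only the s-cis 1,3-diene and adds H2 across its ends, giving the tetrasubstituted ring alkene with its methyl group and leaving the isolated alkenes, the skipped diene and the ketone alone.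

Step 17
Reactants: 27 (4E)-1-{(6S,7R,8S)-11-methyl-8-[(2S,5E)-6-methyl-7-(TBDPS-oxy)hept-5-en-2-yl]-4-methylidenebicyclo[5.4.0]undec-1(11)-en-6-yl}hex-4-en-1-one
Product: 28 tert-butyl{[(2E,6S)-6-{(6S,7R,8S)-6-[(5E)-hepta-1,5-dien-2-yl]-11-methyl-4-methylidenebicyclo[5.4.0]undec-1(11)-en-8-yl}-2-methylhept-2-en-1-yl]oxy}diphenylsilane
Conditions: Ph3PCH3Br, KOtBu, PhMe/THF, 25 → 50 °C
Reagents that add atoms: methylidene(triphenyl)phosphorane, C=P(c1ccccc1)(c1ccccc1)c1ccccc1
Why: Wittig methylenation installs the exocyclic methylidene, and the adjacent centre should hold because its acyl group sits equatorial on ring B, trans to the ring C branch, so any reversible enolisation is expected to return the same epimer.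

Step 18
Reactants: 28 tert-butyl{[(2E,6S)-6-{(6S,7R,8S)-6-[(5E)-hepta-1,5-dien-2-yl]-11-methyl-4-methylidenebicyclo[5.4.0]undec-1(11)-en-8-yl}-2-methylhept-2-en-1-yl]oxy}diphenylsilane
Product: 29 tert-butyl{[(2E,6S)-2-methyl-6-[(1S,2R,3S)-6-methyl-14-methylidenetricyclo[8.4.1.0^{2,7}]pentadeca-6,10-dien-3-yl]hept-2-en-1-yl]oxy}diphenylsilane
Conditions: second-generation Grubbs catalyst RuCl2(=CHPh)(PCy3)(H2IMes) (20 mol%), 1,4-benzoquinone (20 mol%), PhMe (0.001 M), 90 °C
Reagents that add atoms: none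
Why: Ring-closing metathesis between the (E)-propenyl terminus and the ring B methylidene is the only productive pairing (the C14 methylidene could only close a four-membered ring), so it forms seven-membered ring A and the bridgehead trisubstituted alkene, which Bredt's rule allows in a bicyclo[4.4.1]undecene, with loss of propene and no change at any stereocentre.

Step 19
Reactants: 29 tert-butyl{[(2E,6S)-2-methyl-6-[(1S,2R,3S)-6-methyl-14-methylidenetricyclo[8.4.1.0^{2,7}]pentadeca-6,10-dien-3-yl]hept-2-en-1-yl]oxy}diphenylsilane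
Product: 30 (2E,6S)-2-methyl-6-[(1S,2R,3S)-6-methyl-14-methylidenetricyclo[8.4.1.0^{2,7}]pentadeca-6,10-dien-3-yl]hept-2-en-1-ol
Conditions: n-Bu4NF, THF, 0 → 25 °C
Reagents that add atoms: none
Why: Fluoride-mediated desilylation frees the primary allylic alcohol without affecting the four alkenes.

**Compound list**
1 | (S)-citronellal, (3S)-3,7-dimethyloct-6-enal | O=CC[C@@H](C)CCC=C(C)C | starting material
2 | methyl vinyl ketone (but-3-en-2-one) | CC(=O)C=C | starting material
3 | (2S)-2-[(2S)-6-methylhept-5-en-2-yl]-5-oxohexanal | CC(=O)CC[C@@H]([C@@H](C)CCC=C(C)C)C=O | intermediate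
4 | (4S)-4-[(2S)-6-methylhept-5-en-2-yl]cyclohex-2-en-1-one | O=C1CC[C@@H]([C@@H](C)CCC=C(C)C)C=C1 | intermediate
5 | (4S)-4-[(2S,5E)-7-hydroxy-6-methylhept-5-en-2-yl]cyclohex-2-en-1-one | O=C1CC[C@@H]([C@@H](C)CC/C=C(\C)CO)C=C1 | intermediate
6 | (4S)-4-[(2S,5E)-6-methyl-7-(TBDPS-oxy)hept-5-en-2-yl]cyclohex-2-en-1-one | O=C1CC[C@@H]([C@@H](C)CC/C=C(\C)CO[Si](c2ccccc2)(c2ccccc2)C(C)(C)C)C=C1 | intermediate
7 | (4S)-2-(hydroxymethyl)-4-[(2S,5E)-6-methyl-7-(TBDPS-oxy)hept-5-en-2-yl]cyclohex-2-en-1-one | O=C1CC[C@@H]([C@@H](C)CC/C=C(\C)CO[Si](c2ccccc2)(c2ccccc2)C(C)(C)C)C=C1CO | intermediate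
8 | {(3S)-3-[(2S,5E)-6-methyl-7-(TBDPS-oxy)hept-5-en-2-yl]-6-methylidenecyclohex-1-en-1-yl}methanol | C=C1CC[C@@H]([C@@H](C)CC/C=C(\C)CO[Si](c2ccccc2)(c2ccccc2)C(C)(C)C)C=C1CO | intermediate
9 | but-3-en-2-ol (racemic) | C=CC(C)O | starting material
10 | triethyl orthoacetate (1,1,1-triethoxyethane) | CC(OCC)(OCC)OCC | starting material
11 | 3-[(1-ethoxyethenyl)oxy]but-1-ene (ketene acetal) | C=C(OCC)OC(C)C=C | intermediate
12 | ethyl (4E)-hex-4-enoate | CCOC(=O)CC/C=C/C | intermediate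
13 | (4E)-hex-4-enoic acid | OC(=O)CC/C=C/C | intermediate
14 | {(3S)-3-[(2S,5E)-6-methyl-7-(TBDPS-oxy)hept-5-en-2-yl]-6-methylidenecyclohex-1-en-1-yl}methyl (4E)-hex-4-enoate | C=C1CC[C@@H]([C@@H](C)CC/C=C(\C)CO[Si](c2ccccc2)(c2ccccc2)C(C)(C)C)C=C1COC(=O)CC/C=C/C | intermediate
15 | pent-4-en-1-ol | C=CCCCO | starting material
16 | pent-4-enal | C=CCCC=O | intermediate
17 | 2-methylidenepent-4-enal | C=CCC(=C)C=O | intermediate
18 | 2-methylidenepent-4-en-1-ol | C=CCC(=C)CO | intermediate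
19 | 2-(bromomethyl)penta-1,4-diene | C=CCC(=C)CBr | intermediate
20 | dibromomethane | BrCBr | starting material
21 | dibromomethyllithium | [Li]C(Br)Br | intermediate
22 | 1,1-dibromo-3-methylidenehex-5-ene | BrC(Br)CC(=C)CC=C | intermediate
23 | (3-methylidenehex-5-ene-1,1-diyl)bis(bromozinc), geminal dizinc reagent | Br[Zn]C([Zn]Br)CC(=C)CC=C | intermediate
24 | {(3S)-3-[(2S,5E)-6-methyl-7-(TBDPS-oxy)hept-5-en-2-yl]-6-methylidenecyclohex-1-en-1-yl}methyl (6Z,10E)-4-methylidenedodeca-1,6,10-trien-7-yl ether | C=C1CC[C@@H]([C@@H](C)CC/C=C(\C)CO[Si](c2ccccc2)(c2ccccc2)C(C)(C)C)C=C1CO/C(CC/C=C/C)=C\CC(=C)CC=C | intermediate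
25 | (6S,10E)-6-{(1R,6S)-6-[(2S,5E)-6-methyl-7-(TBDPS-oxy)hept-5-en-2-yl]-2,3-dimethylidenecyclohexyl}-4-methylidenedodeca-1,10-dien-7-one | C=C1CC[C@@H]([C@@H](C)CC/C=C(\C)CO[Si](c2ccccc2)(c2ccccc2)C(C)(C)C)[C@H]([C@H](CC(=C)CC=C)C(=O)CC/C=C/C)C1=C | intermediate
26 | (4E)-1-{(6S,7R,8S)-8-[(2S,5E)-6-methyl-7-(TBDPS-oxy)hept-5-en-2-yl]-4,11-dimethylidenebicyclo[5.4.0]undec-1-en-6-yl}hex-4-en-1-one | C=C1CC[C@@H]([C@@H](C)CC/C=C(\C)CO[Si](c2ccccc2)(c2ccccc2)C(C)(C)C)[C@H]3C1=CCC(=C)C[C@@H]3C(=O)CC/C=C/C | intermediate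
27 | (4E)-1-{(6S,7R,8S)-11-methyl-8-[(2S,5E)-6-methyl-7-(TBDPS-oxy)hept-5-en-2-yl]-4-methylidenebicyclo[5.4.0]undec-1(11)-en-6-yl}hex-4-en-1-one | CC1=C2CCC(=C)C[C@H](C(=O)CC/C=C/C)[C@H]2[C@H]([C@@H](C)CC/C=C(\C)CO[Si](c3ccccc3)(c3ccccc3)C(C)(C)C)CC1 | intermediate
28 | tert-butyl{[(2E,6S)-6-{(6S,7R,8S)-6-[(5E)-hepta-1,5-dien-2-yl]-11-methyl-4-methylidenebicyclo[5.4.0]undec-1(11)-en-8-yl}-2-methylhept-2-en-1-yl]oxy}diphenylsilane | CC1=C2CCC(=C)C[C@H](C(=C)CC/C=C/C)[C@H]2[C@H]([C@@H](C)CC/C=C(\C)CO[Si](c3ccccc3)(c3ccccc3)C(C)(C)C)CC1 | intermediate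
29 | tert-butyl{[(2E,6S)-2-methyl-6-[(1S,2R,3S)-6-methyl-14-methylidenetricyclo[8.4.1.0^{2,7}]pentadeca-6,10-dien-3-yl]hept-2-en-1-yl]oxy}diphenylsilane | C=C1CCC=C2CCC3=C(C)CC[C@@H]([C@@H](C)CC/C=C(\C)CO[Si](c4ccccc4)(c4ccccc4)C(C)(C)C)[C@@H]3[C@@H]1C2 | intermediate
30 | (2E,6S)-2-methyl-6-[(1S,2R,3S)-6-methyl-14-methylidenetricyclo[8.4.1.0^{2,7}]pentadeca-6,10-dien-3-yl]hept-2-en-1-ol | C=C1CCC=C2CCC3=C(C)CC[C@@H]([C@@H](C)CC/C=C(\C)CO)[C@@H]3[C@@H]1C2 | target

**Step count and risks**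

Total step count: 19.
Longest linear sequence: 12 steps (1, 2, 3, 4, 5, 8, 14, 15, 16, 17, 18, 19), which is 12/19 of the total. The dibromide branch (steps 9–13) and the acid branch (steps 6–7) run in parallel.

Steps most likely to fail:

Step 4. The Morita–Baylis–Hillman hydroxymethylation may stall because C3 of enone 6 is flanked by the branched C4 substituent. The fallback sets out from 6: α-iodination (I2, pyridine, CH2Cl2) gives (4S)-2-iodo-4-[(2S,5E)-6-methyl-7-(TBDPS-oxy)hept-5-en-2-yl]cyclohex-2-en-1-one F1. A Stille coupling of this iodide with Bu3SnCH2OH (Pd(PPh3)4, dioxane, 80 °C) installs the hydroxymethyl group and comes back to the route at 7.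

Step 14. The ester alkylidenation may be sluggish or give poor Z selectivity, and the enol ether is sensitive. The fallback sets out from 8 and builds the same bond by an ester-enolate Claisen rearrangement. A Johnson–Claisen reaction of 18 with 10 gives ethyl 4-methylidenehept-6-enoate F2, and saponification gives 4-methylidenehept-6-enoic acid F3. Carbodiimide esterification of 8 with this acid gives {(3S)-3-[(2S,5E)-6-methyl-7-(TBDPS-oxy)hept-5-en-2-yl]-6-methylidenecyclohex-1-en-1-yl}methyl 4-methylidenehept-6-enoate F4. An Ireland–Claisen rearrangement (LiN(i-Pr)2, THF, −78 °C; Me3SiCl; 60 °C) goes through the ketene acetal with the chain cis to the allylic oxygen and the same chair, giving (2S)-2-{(1R,6S)-6-[(2S,5E)-6-methyl-7-(TBDPS-oxy)hept-5-en-2-yl]-2,3-dimethylidenecyclohexyl}-4-methylidenehept-6-enoic acid F5. Coupling with MeNHOMe·HCl gives (2S)-2-{(1R,6S)-6-[(2S,5E)-6-methyl-7-(TBDPS-oxy)hept-5-en-2-yl]-2,3-dimethylidenecyclohexyl}-N-methoxy-N-methyl-4-methylidenehept-6-enamide F6. Addition of (E)-CH3CH=CHCH2CH2MgBr comes back to the route at 25.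

Step 18. The bridging ring closure to a bridgehead alkene is the least secure step and has not been modelled. The fallback sets out from 27 and moves the ring closure ahead of the methylenation, so that C14 is a flat carbonyl and no second 1,1-disubstituted alkene is present. Ring-closing metathesis of 27 gives (1S,2R,3S)-6-methyl-3-[(2S,5E)-6-methyl-7-(TBDPS-oxy)hept-5-en-2-yl]tricyclo[8.4.1.0^{2,7}]pentadeca-6,10-dien-14-one F7. Wittig methylenation of this ketone comes back to the route at 29.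

**Further compounds**
F1 | step 4 | (4S)-2-iodo-4-[(2S,5E)-6-methyl-7-(TBDPS-oxy)hept-5-en-2-yl]cyclohex-2-en-1-one | O=C1CC[C@@H]([C@@H](C)CC/C=C(\C)CO[Si](c2ccccc2)(c2ccccc2)C(C)(C)C)C=C1I
F2 | step 14 | ethyl 4-methylidenehept-6-enoate | CCOC(=O)CCC(=C)CC=C
F3 | step 14 | 4-methylidenehept-6-enoic acid | OC(=O)CCC(=C)CC=C
F4 | step 14 | {(3S)-3-[(2S,5E)-6-methyl-7-(TBDPS-oxy)hept-5-en-2-yl]-6-methylidenecyclohex-1-en-1-yl}methyl 4-methylidenehept-6-enoate | C=C1CC[C@@H]([C@@H](C)CC/C=C(\C)CO[Si](c2ccccc2)(c2ccccc2)C(C)(C)C)C=C1COC(=O)CCC(=C)CC=C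
F5 | step 14 | (2S)-2-{(1R,6S)-6-[(2S,5E)-6-methyl-7-(TBDPS-oxy)hept-5-en-2-yl]-2,3-dimethylidenecyclohexyl}-4-methylidenehept-6-enoic acid | C=C1CC[C@@H]([C@@H](C)CC/C=C(\C)CO[Si](c2ccccc2)(c2ccccc2)C(C)(C)C)[C@H]([C@H](CC(=C)CC=C)C(=O)O)C1=C
F6 | step 14 | (2S)-2-{(1R,6S)-6-[(2S,5E)-6-methyl-7-(TBDPS-oxy)hept-5-en-2-yl]-2,3-dimethylidenecyclohexyl}-N-methoxy-N-methyl-4-methylidenehept-6-enamide | C=C1CC[C@@H]([C@@H](C)CC/C=C(\C)CO[Si](c2ccccc2)(c2ccccc2)C(C)(C)C)[C@H]([C@H](CC(=C)CC=C)C(=O)N(C)OC)C1=C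
F7 | step 18 | (1S,2R,3S)-6-methyl-3-[(2S,5E)-6-methyl-7-(TBDPS-oxy)hept-5-en-2-yl]tricyclo[8.4.1.0^{2,7}]pentadeca-6,10-dien-14-one | O=C1CCC=C2CCC3=C(C)CC[C@@H]([C@@H](C)CC/C=C(\C)CO[Si](c4ccccc4)(c4ccccc4)C(C)(C)C)[C@@H]3[C@@H]1C2
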